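A direct plan would grow the chain one diaryl ether bond at a time. The phenoxide of a two-ring iodophenol A1 would be O-arylated by a diaryliodonium salt, the aryl iodide of each product would be oxidised to the next iodonium salt, and the permethyl ether A2 reached in this way would be demethylated. Its weakest steps would be these:
- The repeated peracid oxidation of ever larger, very electron-rich oligo(aryl ether) iodides to trivalent iodine, because ring oxidation would compete and every loss would fall on the whole linear chain.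
- The arylation of doubly ortho-substituted phenoxides, because it would be repeated on the most valuable material.
- The cleavage of 21 methyl ethers with BBr3, because it would rarely go to completion cleanly and would leave an air-sensitive polyphenol in strong acid.

The new route forms no aryl–O bond between two arenes. Rings B, D, F and H are 1,3,5-trioxygenated benzenes with a fourth oxygen at C4, so each is assembled from three oxygen-bearing C2 units: an aryloxyketene (C3, C4), benzyloxyacetylene (C5, C6) and an aryl ethynyl ether (C1, C2). A Danheiser benzannulation of the cyclobutenone made from the first two with the third closes the ring with both ether links and all four oxygens in place. The ether oxygens are ordinary phenol oxygens of rings A, C, E and G, attached to sp3 or sp carbon, so no oxidation of large electron-rich intermediates occurs, and benzyl ethers end in one neutral hydrogenolysis.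

Key step: step 15

Remarks on the chemistry:
- Rings are lettered A to H from the 2,4,6-trihydroxyphenyl end. In rings B, D and F, C1 carries the oxygen to the preceding ring, C4 the oxygen to the following ring, and C3 and C5 the hydroxyls. In rings C, E and G, C1 carries the oxygen to the preceding ring, C2 the oxygen to the following ring, and C3 to C5 the hydroxyls.
- The target has no stereocentre. Cyclobutenones 15 and 18 are racemic and their stereocentre is destroyed in the ring synthesis.
- The (E) geometry of the 1,2-dichlorovinyl ethers is the one expected from anti addition to dichloroacetylene; it is of no consequence, since the group ends as an alkyne.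
- Commercial availability of 1, 10, 16 and 19 is assumed.
- Steps 17, 19 and 21 repeat the key step. In steps 17 and 19 cyclobutenone 15 opens by the same ring opening to the same vinylketene; this is one compound, 26, and it is entered at step 15, where it first forms.

Step 1
Reactants: 1 2,3,4-trihydroxybenzaldehyde
Product: 2 2,3,4-tris(benzyloxy)benzaldehyde
Conditions: BnBr (3.6 equiv), K2CO3 (4 equiv), DMF, 60 °C
Reagents that add atoms: benzyl bromide BrCc1ccccc1
Why: Williamson ether synthesis in which excess halide and base also alkylate the hydrogen-bonded 2-hydroxyl; benzyl is chosen so that every protecting group can leave in one hydrogenolysis at the end.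

Step 2
Reactants: 2 2,3,4-tris(benzyloxy)benzaldehyde
Product: 4 2,3,4-tris(benzyloxy)phenol, via aryl formate 3 (not isolated)
Conditions: mCPBA (1.3 equiv), NaHCO3, CH2Cl2, 0 °C to rt; then K2CO3 (cat.), MeOH, rt
Reagents that add atoms: 3-chloroperbenzoic acid OOC(=O)c1cccc(Cl)c1
Why: Baeyer–Villiger (Dakin-type) oxidation in which the electron-rich aryl group migrates to oxygen, followed by methanolysis of the formate.

Step 3
Reactants: 4 2,3,4-tris(benzyloxy)phenol
Product: 5 3,4,5-tris(benzyloxy)-2-hydroxybenzaldehyde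
Conditions: MgCl2 (2 equiv), Et3N (4 equiv), (CH2O)n (6 equiv), MeCN, reflux; aq. HCl
Reagents that add atoms: paraformaldehyde (as formaldehyde) C=O
Why: Magnesium-mediated ortho-formylation of a phenol (Casnati–Skattebøl), in which the magnesium phenoxide directs formaldehyde to the only free ortho position and a second formaldehyde oxidises the benzylic alkoxide to the aldehyde.

Step 4
Reactants: 5 3,4,5-tris(benzyloxy)-2-hydroxybenzaldehyde
Product: 6 3,4,5-tris(benzyloxy)-2-[(E)-1,2-dichloroethenyloxy]benzaldehyde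
Conditions: Cl2C=CHCl (2 equiv), K2CO3 (2.5 equiv), DMF, 70 °C, Ar
Reagents that add atoms: trichloroethylene ClC=C(Cl)Cl
Why: First stage of the Greene ynol ether synthesis: base converts trichloroethylene into dichloroacetylene and anti addition of the phenoxide gives the (E)-1,2-dichlorovinyl ether, a base-stable latent ethynyl ether that should not react with ketenes.

Step 5
Reactants: 6 3,4,5-tris(benzyloxy)-2-[(E)-1,2-dichloroethenyloxy]benzaldehyde
Product: 8 3,4,5-tris(benzyloxy)-2-[(E)-1,2-dichloroethenyloxy]phenol, via aryl formate 7 (not isolated)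
Conditions: mCPBA (1.2 equiv), NaHCO3, CH2Cl2, 0 °C to rt; then K2CO3 (cat.), MeOH, 0 °C
Reagents that add atoms: 3-chloroperbenzoic acid OOC(=O)c1cccc(Cl)c1
Why: Baeyer–Villiger (Dakin-type) oxidation of the electron-rich aldehyde, which should be much faster than epoxidation of the electron-poor dichloroalkene; methanolysis frees the phenol oxygen that will link to a 1,4-linked ring.

Step 6
Reactants: 8 3,4,5-tris(benzyloxy)-2-[(E)-1,2-dichloroethenyloxy]phenol
Product: 9 {3,4,5-tris(benzyloxy)-2-[(E)-1,2-dichloroethenyloxy]phenoxy}acetic acid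
Conditions: NaH (2.3 equiv), BrCH2CO2H (1.1 equiv), THF–DMF, 0 °C to rt; aq. HCl
Reagents that add atoms: bromoacetic acid OC(=O)CBr
Why: Williamson alkylation of the phenoxide with sodium bromoacetate (SN2 at an sp3 carbon, little affected by the ortho substituent) gives the aryloxyacetic acid that serves as ketene precursor.

Step 7
Reactants: 10 benzyl alcohol
Product: 11 benzyl (E)-1,2-dichloroethenyl ether
Conditions: KH (1.2 equiv), THF, 0 °C; Cl2C=CHCl (1.2 equiv), rt
Reagents that add atoms: trichloroethylene ClC=C(Cl)Cl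
Why: First stage of the Greene ynol ether synthesis as in step 4, here with an alkoxide.

Step 8
Reactants: 11 benzyl (E)-1,2-dichloroethenyl ether
Product: 12 benzyloxyacetylene (benzyl ethynyl ether), kept as a cold ether solution
Conditions: n-BuLi (2.3 equiv), Et2O, −78 to −40 °C; H2O, −78 °C; cold extraction, solution dried over K2CO3 and used the same day
Reagents that add atoms: none
Why: Second stage of the Greene synthesis: n-BuLi eliminates HCl, exchanges the remaining chlorine for lithium and the quench protonates the alkynyllithium; the ether is neither concentrated nor warmed because benzyl alkynyl ethers rearrange on heating.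

Step 9
Reactants: 9 {3,4,5-tris(benzyloxy)-2-[(E)-1,2-dichloroethenyloxy]phenoxy}acetic acid; 12 benzyloxyacetylene
Product: 15 3-(benzyloxy)-4-{3,4,5-tris(benzyloxy)-2-[(E)-1,2-dichloroethenyloxy]phenoxy}cyclobut-2-en-1-one (racemic), via acid chloride 13 (not isolated), via aryloxyketene 14 (not isolated)
Conditions: 9, (COCl)2 (1.5 equiv), DMF (cat.), CH2Cl2, rt, evaporation; then slow addition to 12 (2.5 equiv), Et3N (1.5 equiv), Et2O, 0 °C to rt
Reagents that add atoms: none
Why: Dehydrochlorination of the acid chloride gives the aryloxyketene, and the ketene–ynol ether [2+2] cycloaddition joins the nucleophilic CH carbon of 12 to the ketene carbonyl carbon, which places benzyloxy at C3 and aryloxy at C4 of the cyclobutenone; the new stereocentre is racemic and is destroyed in the benzannulation.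

Step 10
Reactants: 16 benzyloxyacetyl chloride; 12 benzyloxyacetylene
Product: 18 3,4-bis(benzyloxy)cyclobut-2-en-1-one (racemic), via benzyloxyketene 17 (not isolated)
Conditions: 16 added slowly to 12 (1.5 equiv), Et3N (1.3 equiv), Et2O, 0 °C to rt
Reagents that add atoms: none
Why: The same ketene–ynol ether [2+2] cycloaddition as in step 9, with the same regiochemistry, gives the cyclobutenone for ring H.

Step 11
Reactants: 19 1,3,5-tris(benzyloxy)benzene
Product: 21 2,4,6-tris(benzyloxy)benzaldehyde, via iminium chloride 20 (not isolated)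
Conditions: POCl3 (1.3 equiv), DMF, 0 °C to rt; then aq. NaOAc
Reagents that add atoms: N,N-dimethylformamide CN(C)C=O; water O
Why: Vilsmeier–Haack formylation of the highly activated arene, whose three free positions are equivalent.

Step 12
Reactants: 21 2,4,6-tris(benzyloxy)benzaldehyde
Product: 23 2,4,6-tris(benzyloxy)phenol, via aryl formate 22 (not isolated)
Conditions: mCPBA (1.2 equiv), NaHCO3, CH2Cl2, 0 °C; then K2CO3 (cat.), MeOH, Ar
Reagents that add atoms: 3-chloroperbenzoic acid OOC(=O)c1cccc(Cl)c1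
Why: Baeyer–Villiger (Dakin-type) oxidation as in step 2; buffer and inert gas protect the very electron-rich phenol.

Step 13
Reactants: 23 2,4,6-tris(benzyloxy)phenol
Product: 24 1,3,5-tris(benzyloxy)-2-[(E)-1,2-dichloroethenyloxy]benzene
Conditions: Cl2C=CHCl (2 equiv), K2CO3 (2.5 equiv), DMF, 70 °C, Ar
Reagents that add atoms: trichloroethylene ClC=C(Cl)Cl
Why: First stage of the Greene synthesis as in step 4; the doubly flanked phenoxide adds readily to the slim, linear dichloroacetylene, so the hindrance that hampers O-arylation of such phenols plays no part.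

Step 14
Reactants: 24 1,3,5-tris(benzyloxy)-2-[(E)-1,2-dichloroethenyloxy]benzene
Product: 25 1,3,5-tris(benzyloxy)-2-(ethynyloxy)benzene (ring A ethynyl ether)
Conditions: n-BuLi (2.3 equiv), THF, −78 °C; H2O, −78 to 0 °C; used at once
Reagents that add atoms: none
Why: Second stage of the Greene synthesis as in step 8; benzyl ethers should not be metalated at −78 °C.

Step 15
Reactants: 25 ring A ethynyl ether; 15 cyclobutenone
Product: 28 three-ring dichlorovinyl ether, 1,3-bis(benzyloxy)-2-{3,4,5-tris(benzyloxy)-2-[(E)-1,2-dichloroethenyloxy]phenoxy}-5-[2,4,6-tris(benzyloxy)phenoxy]benzene (rings A–B–C), via vinylketene 26 (not isolated), via three-ring phenol 27 (not isolated)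
Conditions: 25 (1.0 equiv), 15 (1.3 equiv), toluene, 80 °C then 110 °C, Ar; then K2CO3, MeOH–THF, rt; then solvent exchange, BnBr, K2CO3, DMF, rt
Reagents that add atoms: benzyl bromide BrCc1ccccc1
Why: Danheiser benzannulation: at 80 °C cyclobutenone 15 opens in a 4π electrocyclic reaction to vinylketene 26 (aryloxy group at C4 turning outward), and the nucleophilic CH carbon of ynol ether 25 attacks the ketene carbonyl carbon in a [2+2] cycloaddition that leaves the ring-A oxygen β to the new carbonyl. The cycloadduct reopens (4π) to a dienylketene, which closes ring B by a thermal 6π electrocyclisation that joins the ketene carbon to the former C4 of 15 (six-membered carbocycle); enolisation then gives phenol 27. The closest known reaction is the benzannulation of cyclobutenones with alkoxy- and siloxyalkynes to resorcinol monoethers. No stereocentre is formed and the one of 15 is destroyed. The step needs regiocontrol and chemoselectivity: the polarity of the ynol ether puts the ring-A oxygen at C1, meta to the new hydroxyl at C3, the ring-C oxygen comes from C4 of 15 and lies between that hydroxyl and the benzyloxy group at C5, and the dichlorovinyl ether of 15 does not react with ketenes, so 15 cannot add to itself. The phenol is benzylated in the same flask because a free hydroxyl would capture the ketene of the next cycle.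

Step 16
Reactants: 28 three-ring dichlorovinyl ether
Product: 29 three-ring ethynyl ether, 1,3-bis(benzyloxy)-2-[3,4,5-tris(benzyloxy)-2-(ethynyloxy)phenoxy]-5-[2,4,6-tris(benzyloxy)phenoxy]benzene
Conditions: n-BuLi (2.3 equiv), THF, −78 °C; H2O, −78 to 0 °C; used at once
Reagents that add atoms: none
Why: Second stage of the Greene synthesis (elimination of HCl, chlorine–lithium exchange, protonation) at −78 °C, where neither benzyl ethers nor diaryl ethers should be metalated.

Step 17
Reactants: 29 three-ring ethynyl ether; 15 cyclobutenone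
Product: 31 five-ring dichlorovinyl ether (rings A–E; 29 whose ethynyl carbons have become C1 and C2 of ring D; ring D is 3,5-bis(benzyloxy)-1,4-phenylene and its C4 oxygen carries ring E, 3,4,5-tris(benzyloxy)-2-[(E)-1,2-dichloroethenyloxy]phenyl), via five-ring phenol 30 (not isolated)
Conditions: 29 (1.0 equiv), 15 (1.3 equiv), toluene, 80 °C then 110 °C, Ar; then K2CO3, MeOH–THF, rt; then solvent exchange, BnBr, K2CO3, DMF, rt
Reagents that add atoms: benzyl bromide BrCc1ccccc1
Why: Second Danheiser benzannulation, in which cyclobutenone 15 opens again as in step 15 and the same cascade, under the same regiochemical control, builds ring D between the ring-C oxygen (on the alkyne carbon) and the ring-E oxygen (on C4 of 15), after which the new phenol is benzylated in the same flask.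

Step 18
Reactants: 31 five-ring dichlorovinyl ether
Product: 32 five-ring ethynyl ether (31 with ethynyloxy in place of the dichloroethenyloxy group on ring E)
Conditions: n-BuLi (2.3 equiv), THF, −78 °C; H2O, −78 to 0 °C; used at once
Reagents that add atoms: none
Why: Second stage of the Greene synthesis as in step 16.

Step 19
Reactants: 32 five-ring ethynyl ether; 15 cyclobutenone
Product: 34 seven-ring dichlorovinyl ether (rings A–G; 32 whose ethynyl carbons have become C1 and C2 of ring F; ring F is 3,5-bis(benzyloxy)-1,4-phenylene and its C4 oxygen carries ring G, 3,4,5-tris(benzyloxy)-2-[(E)-1,2-dichloroethenyloxy]phenyl), via seven-ring phenol 33 (not isolated)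
Conditions: 32 (1.0 equiv), 15 (1.3 equiv), toluene, 80 °C then 110 °C, Ar; then K2CO3, MeOH–THF, rt; then solvent exchange, BnBr, K2CO3, DMF, rt
Reagents that add atoms: benzyl bromide BrCc1ccccc1
Why: Third Danheiser benzannulation, in which cyclobutenone 15 opens again as in step 15 and the same cascade builds ring F; the reacting groups sit at the chain end and their surroundings are the same as in step 17.

Step 20
Reactants: 34 seven-ring dichlorovinyl ether
Product: 35 seven-ring ethynyl ether (34 with ethynyloxy in place of the dichloroethenyloxy group on ring G)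
Conditions: n-BuLi (2.3 equiv), THF, −78 °C; H2O, −78 to 0 °C; used at once
Reagents that add atoms: none
Why: Second stage of the Greene synthesis as in step 16.

Step 21
Reactants: 35 seven-ring ethynyl ether; 18 3,4-bis(benzyloxy)cyclobut-2-en-1-one
Product: 37 eight-ring icosa-O-benzyl ether of the target (rings A–H; all hydroxyls benzylated except the one at C3 of ring H), via vinylketene 36 (not isolated)
Conditions: 35 (1.0 equiv), 18 (2 equiv), toluene, 80 °C then 110 °C, Ar; then K2CO3, MeOH–THF, rt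
Reagents that add atoms: none
Why: Fourth Danheiser benzannulation builds ring H: the benzyloxy groups at C3 and C4 of 18 and the ketene carbonyl give the 3,4,5-trioxygenated ring, the ring-G oxygen ends at C1, and the new phenol is left free because no ketene follows.

Step 22
Reactants: 37 eight-ring icosa-O-benzyl ether
Product: 38 CNP0206369.0 (target)
Conditions: H2 (4 bar), Pd/C or Pd(OH)2/C, THF–MeOH (degassed), rt; filtration and reversed-phase purification under Ar
Reagents that add atoms: none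
Why: Hydrogenolysis of the 20 benzyl ethers under neutral conditions should leave the diaryl ether bonds intact and free all hydroxyls; the target has no stereocentre.

## Compound list

1 | 2,3,4-trihydroxybenzaldehyde | O=Cc1ccc(O)c(O)c1O | starting material
2 | 2,3,4-tris(benzyloxy)benzaldehyde | O=Cc1ccc(OCc2ccccc2)c(OCc2ccccc2)c1OCc1ccccc1 | intermediate
3 | 2,3,4-tris(benzyloxy)phenyl formate | O=COc1ccc(OCc2ccccc2)c(OCc2ccccc2)c1OCc1ccccc1 | intermediate
4 | 2,3,4-tris(benzyloxy)phenol | Oc1ccc(OCc2ccccc2)c(OCc2ccccc2)c1OCc1ccccc1 | intermediate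
5 | 3,4,5-tris(benzyloxy)-2-hydroxybenzaldehyde | O=Cc1cc(OCc2ccccc2)c(OCc2ccccc2)c(OCc2ccccc2)c1O | intermediate
6 | 3,4,5-tris(benzyloxy)-2-[(E)-1,2-dichloroethenyloxy]benzaldehyde | O=Cc1cc(OCc2ccccc2)c(OCc2ccccc2)c(OCc2ccccc2)c1O/C(Cl)=C\Cl | intermediate
7 | 3,4,5-tris(benzyloxy)-2-[(E)-1,2-dichloroethenyloxy]phenyl formate | O=COc1cc(OCc2ccccc2)c(OCc2ccccc2)c(OCc2ccccc2)c1O/C(Cl)=C\Cl | intermediate
8 | 3,4,5-tris(benzyloxy)-2-[(E)-1,2-dichloroethenyloxy]phenol | Oc1cc(OCc2ccccc2)c(OCc2ccccc2)c(OCc2ccccc2)c1O/C(Cl)=C\Cl | intermediate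
9 | {3,4,5-tris(benzyloxy)-2-[(E)-1,2-dichloroethenyloxy]phenoxy}acetic acid | OC(=O)COc1cc(OCc2ccccc2)c(OCc2ccccc2)c(OCc2ccccc2)c1O/C(Cl)=C\Cl | intermediate
10 | benzyl alcohol | OCc1ccccc1 | starting material
11 | benzyl (E)-1,2-dichloroethenyl ether | Cl/C=C(/Cl)OCc1ccccc1 | intermediate
12 | benzyloxyacetylene (benzyl ethynyl ether) | C#COCc1ccccc1 | intermediate
13 | {3,4,5-tris(benzyloxy)-2-[(E)-1,2-dichloroethenyloxy]phenoxy}acetyl chloride | ClC(=O)COc1cc(OCc2ccccc2)c(OCc2ccccc2)c(OCc2ccccc2)c1O/C(Cl)=C\Cl | intermediate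
14 | 2-{3,4,5-tris(benzyloxy)-2-[(E)-1,2-dichloroethenyloxy]phenoxy}ethen-1-one (aryloxyketene) | O=C=COc1cc(OCc2ccccc2)c(OCc2ccccc2)c(OCc2ccccc2)c1O/C(Cl)=C\Cl | intermediate
15 | 3-(benzyloxy)-4-{3,4,5-tris(benzyloxy)-2-[(E)-1,2-dichloroethenyloxy]phenoxy}cyclobut-2-en-1-one (racemic) | O=C1C=C(OCc2ccccc2)C1Oc1cc(OCc2ccccc2)c(OCc2ccccc2)c(OCc2ccccc2)c1O/C(Cl)=C\Cl | intermediate
16 | benzyloxyacetyl chloride | O=C(Cl)COCc1ccccc1 | starting material
17 | benzyloxyketene | O=C=COCc1ccccc1 | intermediate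
18 | 3,4-bis(benzyloxy)cyclobut-2-en-1-one (racemic) | O=C1C=C(OCc2ccccc2)C1OCc1ccccc1 | intermediate
19 | 1,3,5-tris(benzyloxy)benzene | c1ccc(COc2cc(OCc3ccccc3)cc(OCc3ccccc3)c2)cc1 | starting material
20 | N,N-dimethyl-[2,4,6-tris(benzyloxy)phenyl]methaniminium chloride | C[N+](C)=Cc1c(OCc2ccccc2)cc(OCc2ccccc2)cc1OCc1ccccc1.[Cl-] | intermediate
21 | 2,4,6-tris(benzyloxy)benzaldehyde | O=Cc1c(OCc2ccccc2)cc(OCc2ccccc2)cc1OCc1ccccc1 | intermediate
22 | 2,4,6-tris(benzyloxy)phenyl formate | O=COc1c(OCc2ccccc2)cc(OCc2ccccc2)cc1OCc1ccccc1 | intermediate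
23 | 2,4,6-tris(benzyloxy)phenol | Oc1c(OCc2ccccc2)cc(OCc2ccccc2)cc1OCc1ccccc1 | intermediate
24 | 1,3,5-tris(benzyloxy)-2-[(E)-1,2-dichloroethenyloxy]benzene | Cl/C=C(/Cl)Oc1c(OCc2ccccc2)cc(OCc2ccccc2)cc1OCc1ccccc1 | intermediate
25 | 1,3,5-tris(benzyloxy)-2-(ethynyloxy)benzene (ring A ethynyl ether) | C#COc1c(OCc2ccccc2)cc(OCc2ccccc2)cc1OCc1ccccc1 | intermediate
26 | (3Z)-3-(benzyloxy)-4-{3,4,5-tris(benzyloxy)-2-[(E)-1,2-dichloroethenyloxy]phenoxy}buta-1,3-dien-1-one (vinylketene from 15) | O=C=C/C(OCc1ccccc1)=C/Oc1cc(OCc2ccccc2)c(OCc2ccccc2)c(OCc2ccccc2)c1O/C(Cl)=C\Cl | intermediate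
27 | three-ring phenol, 3-(benzyloxy)-2-{3,4,5-tris(benzyloxy)-2-[(E)-1,2-dichloroethenyloxy]phenoxy}-5-[2,4,6-tris(benzyloxy)phenoxy]phenol | c9ccccc9COc1cc(OCc9ccccc9)c(Oc2cc(O)c(Oc3cc(OCc9ccccc9)c(OCc9ccccc9)c(OCc9ccccc9)c3O/C(Cl)=C\Cl)c(OCc9ccccc9)c2)c(OCc9ccccc9)c1 | intermediate
28 | three-ring dichlorovinyl ether, 1,3-bis(benzyloxy)-2-{3,4,5-tris(benzyloxy)-2-[(E)-1,2-dichloroethenyloxy]phenoxy}-5-[2,4,6-tris(benzyloxy)phenoxy]benzene | c9ccccc9COc1cc(OCc9ccccc9)c(Oc2cc(OCc9ccccc9)c(Oc3cc(OCc9ccccc9)c(OCc9ccccc9)c(OCc9ccccc9)c3O/C(Cl)=C\Cl)c(OCc9ccccc9)c2)c(OCc9ccccc9)c1 | intermediate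
29 | three-ring ethynyl ether, 1,3-bis(benzyloxy)-2-[3,4,5-tris(benzyloxy)-2-(ethynyloxy)phenoxy]-5-[2,4,6-tris(benzyloxy)phenoxy]benzene | c9ccccc9COc1cc(OCc9ccccc9)c(Oc2cc(OCc9ccccc9)c(Oc3cc(OCc9ccccc9)c(OCc9ccccc9)c(OCc9ccccc9)c3OC#C)c(OCc9ccccc9)c2)c(OCc9ccccc9)c1 | intermediate
30 | five-ring phenol (rings A–E; ring D 3-(benzyloxy)-5-hydroxy-1,4-phenylene; ring E with the (E)-1,2-dichloroethenyloxy group) | c9ccccc9COc1cc(OCc9ccccc9)c(Oc2cc(OCc9ccccc9)c(Oc3cc(OCc9ccccc9)c(OCc9ccccc9)c(OCc9ccccc9)c3Oc3cc(O)c(Oc4cc(OCc9ccccc9)c(OCc9ccccc9)c(OCc9ccccc9)c4O/C(Cl)=C\Cl)c(OCc9ccccc9)c3)c(OCc9ccccc9)c2)c(OCc9ccccc9)c1 | intermediate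
31 | five-ring dichlorovinyl ether (rings A–E; benzyl ether of 30) | c9ccccc9COc1cc(OCc9ccccc9)c(Oc2cc(OCc9ccccc9)c(Oc3cc(OCc9ccccc9)c(OCc9ccccc9)c(OCc9ccccc9)c3Oc3cc(OCc9ccccc9)c(Oc4cc(OCc9ccccc9)c(OCc9ccccc9)c(OCc9ccccc9)c4O/C(Cl)=C\Cl)c(OCc9ccccc9)c3)c(OCc9ccccc9)c2)c(OCc9ccccc9)c1 | intermediate
32 | five-ring ethynyl ether (31 with ethynyloxy on ring E) | c9ccccc9COc1cc(OCc9ccccc9)c(Oc2cc(OCc9ccccc9)c(Oc3cc(OCc9ccccc9)c(OCc9ccccc9)c(OCc9ccccc9)c3Oc3cc(OCc9ccccc9)c(Oc4cc(OCc9ccccc9)c(OCc9ccccc9)c(OCc9ccccc9)c4OC#C)c(OCc9ccccc9)c3)c(OCc9ccccc9)c2)c(OCc9ccccc9)c1 | intermediate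
33 | seven-ring phenol (rings A–G; ring F 3-(benzyloxy)-5-hydroxy-1,4-phenylene; ring G with the (E)-1,2-dichloroethenyloxy group) | c9ccccc9COc1cc(OCc9ccccc9)c(Oc2cc(OCc9ccccc9)c(Oc3cc(OCc9ccccc9)c(OCc9ccccc9)c(OCc9ccccc9)c3Oc3cc(OCc9ccccc9)c(Oc4cc(OCc9ccccc9)c(OCc9ccccc9)c(OCc9ccccc9)c4Oc4cc(O)c(Oc5cc(OCc9ccccc9)c(OCc9ccccc9)c(OCc9ccccc9)c5O/C(Cl)=C\Cl)c(OCc9ccccc9)c4)c(OCc9ccccc9)c3)c(OCc9ccccc9)c2)c(OCc9ccccc9)c1 | intermediate
34 | seven-ring dichlorovinyl ether (rings A–G; benzyl ether of 33) | c9ccccc9COc1cc(OCc9ccccc9)c(Oc2cc(OCc9ccccc9)c(Oc3cc(OCc9ccccc9)c(OCc9ccccc9)c(OCc9ccccc9)c3Oc3cc(OCc9ccccc9)c(Oc4cc(OCc9ccccc9)c(OCc9ccccc9)c(OCc9ccccc9)c4Oc4cc(OCc9ccccc9)c(Oc5cc(OCc9ccccc9)c(OCc9ccccc9)c(OCc9ccccc9)c5O/C(Cl)=C\Cl)c(OCc9ccccc9)c4)c(OCc9ccccc9)c3)c(OCc9ccccc9)c2)c(OCc9ccccc9)c1 | intermediate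
35 | seven-ring ethynyl ether (34 with ethynyloxy on ring G) | c9ccccc9COc1cc(OCc9ccccc9)c(Oc2cc(OCc9ccccc9)c(Oc3cc(OCc9ccccc9)c(OCc9ccccc9)c(OCc9ccccc9)c3Oc3cc(OCc9ccccc9)c(Oc4cc(OCc9ccccc9)c(OCc9ccccc9)c(OCc9ccccc9)c4Oc4cc(OCc9ccccc9)c(Oc5cc(OCc9ccccc9)c(OCc9ccccc9)c(OCc9ccccc9)c5OC#C)c(OCc9ccccc9)c4)c(OCc9ccccc9)c3)c(OCc9ccccc9)c2)c(OCc9ccccc9)c1 | intermediate
36 | (3Z)-3,4-bis(benzyloxy)buta-1,3-dien-1-one (vinylketene from 18) | O=C=C/C(OCc1ccccc1)=C/OCc1ccccc1 | intermediate
37 | eight-ring icosa-O-benzyl ether of the target (rings A–H; free hydroxyl at C3 of ring H) | c9ccccc9COc1cc(OCc9ccccc9)c(Oc2cc(OCc9ccccc9)c(Oc3cc(OCc9ccccc9)c(OCc9ccccc9)c(OCc9ccccc9)c3Oc3cc(OCc9ccccc9)c(Oc4cc(OCc9ccccc9)c(OCc9ccccc9)c(OCc9ccccc9)c4Oc4cc(OCc9ccccc9)c(Oc5cc(OCc9ccccc9)c(OCc9ccccc9)c(OCc9ccccc9)c5Oc5cc(O)c(OCc9ccccc9)c(OCc9ccccc9)c5)c(OCc9ccccc9)c4)c(OCc9ccccc9)c3)c(OCc9ccccc9)c2)c(OCc9ccccc9)c1 | intermediate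
38 | CNP0206369.0 (eight-ring polyhydroxylated oligo(aryl ether); achiral) | Oc1cc(O)c(Oc2cc(O)c(Oc3cc(O)c(O)c(O)c3Oc3cc(O)c(Oc4cc(O)c(O)c(O)c4Oc4cc(O)c(Oc5cc(O)c(O)c(O)c5Oc5cc(O)c(O)c(O)c5)c(O)c4)c(O)c3)c(O)c2)c(O)c1 | target

Total: 22 steps. Longest linear sequence: 15 steps (steps 1 to 6, 9 and 15 to 22).

Steps most likely to fail:

1. Step 15 (the same holds for its repeats, steps 17, 19 and 21). The vinylketene forms only at about 80 °C, where the terminal aryl ethynyl ether may oligomerise faster than it is captured, and the phenol formed may be acylated by remaining ketene. The fallback would form the same vinylketene 26 at room temperature by 1,4-dehydrochlorination of an acid chloride, so that the alkyne meets the ketene cold. Setting out from phenol 8, alkylation with ethyl 4-chloroacetoacetate (K2CO3, acetone) would give ethyl 4-{3,4,5-tris(benzyloxy)-2-[(E)-1,2-dichloroethenyloxy]phenoxy}-3-oxobutanoate F1. Mitsunobu O-benzylation of its enol (benzyl alcohol, PPh3, diisopropyl azodicarboxylate) would give the (E)-enol ether ester F2, saponification (LiOH, THF–H2O) the acid F3, and oxalyl chloride the acid chloride F4. Slow addition of Et3N to F4 and 25 in CH2Cl2 at 20 °C would release 26 in the presence of the alkyne; the cycloadduct would then be warmed in toluene without free alkyne. The route would be rejoined at phenol 27, and F4 would likewise replace 15 in steps 17 and 19.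

2. Step 9 (and step 10). The benzyl alkynyl ether 12 may rearrange or oligomerise, or ketene 14 may dimerise, before the cycloaddition takes place. The fallback would bring in the benzyl group after the four-membered ring is made. Setting out from acid chloride 13, Et3N and commercial ethoxyacetylene (stable, usable in large excess) would give 3-ethoxy-4-{3,4,5-tris(benzyloxy)-2-[(E)-1,2-dichloroethenyloxy]phenoxy}cyclobut-2-en-1-one F5. Acid-catalysed vinylogous transesterification with benzyl alcohol (camphorsulfonic acid, toluene, ethanol removed under reduced pressure) would return to 15.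

3. Step 22. The hydrogenolysis may stall as partly debenzylated, poorly soluble intermediates foul the catalyst, and the polyphenol may oxidise in air during filtration. The fallback would be a non-reductive Lewis-acid debenzylation of 37 with BCl3 and pentamethylbenzene (cation scavenger) in CH2Cl2 at −78 °C with a methanol quench, which would give 38 directly and makes no new compound (F0).

## Further compounds

F1 | step 15 | ethyl 4-{3,4,5-tris(benzyloxy)-2-[(E)-1,2-dichloroethenyloxy]phenoxy}-3-oxobutanoate | CCOC(=O)CC(=O)COc1cc(OCc2ccccc2)c(OCc2ccccc2)c(OCc2ccccc2)c1O/C(Cl)=C\Cl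
F2 | step 15 | ethyl (E)-3-(benzyloxy)-4-{3,4,5-tris(benzyloxy)-2-[(E)-1,2-dichloroethenyloxy]phenoxy}but-2-enoate | CCOC(=O)/C=C(/OCc1ccccc1)COc1cc(OCc2ccccc2)c(OCc2ccccc2)c(OCc2ccccc2)c1O/C(Cl)=C\Cl
F3 | step 15 | (E)-3-(benzyloxy)-4-{3,4,5-tris(benzyloxy)-2-[(E)-1,2-dichloroethenyloxy]phenoxy}but-2-enoic acid | OC(=O)/C=C(/OCc1ccccc1)COc1cc(OCc2ccccc2)c(OCc2ccccc2)c(OCc2ccccc2)c1O/C(Cl)=C\Cl
F4 | step 15 | (E)-3-(benzyloxy)-4-{3,4,5-tris(benzyloxy)-2-[(E)-1,2-dichloroethenyloxy]phenoxy}but-2-enoyl chloride | ClC(=O)/C=C(/OCc1ccccc1)COc1cc(OCc2ccccc2)c(OCc2ccccc2)c(OCc2ccccc2)c1O/C(Cl)=C\Cl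
F5 | step 9 | 3-ethoxy-4-{3,4,5-tris(benzyloxy)-2-[(E)-1,2-dichloroethenyloxy]phenoxy}cyclobut-2-en-1-one (racemic) | CCOC1=CC(=O)C1Oc1cc(OCc2ccccc2)c(OCc2ccccc2)c(OCc2ccccc2)c1O/C(Cl)=C\Cl
F0 | step 22 | none | none
A1 | direct plan | 6-(4-iodo-2,6-dimethoxyphenoxy)-2,3,4-trimethoxyphenol | COc1cc(I)cc(OC)c1Oc1cc(OC)c(OC)c(OC)c1O
A2 | direct plan | henicosa-O-methyl ether of the target | COc1cc(OC)c(Oc2cc(OC)c(Oc3cc(OC)c(OC)c(OC)c3Oc3cc(OC)c(Oc4cc(OC)c(OC)c(OC)c4Oc4cc(OC)c(Oc5cc(OC)c(OC)c(OC)c5Oc5cc(OC)c(OC)c(OC)c5)c(OC)c4)c(OC)c3)c(OC)c2)c(OC)c1
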